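The γ-lactone ring (O–C6–C7–C11–C12) is closed by stitching in carbon dioxide, which supplies C12 and the ring oxygen. CO2 is inserted between the vinylic carbon C11 (C11=C13, carried as an alkenylboronate) and C6, which is allylic to the C4=C5 olefin and carries a tert-butyl carbonate. In one flask a copper-catalysed carboxylation forms C11–C12 and a palladium-catalysed allylic substitution by the new carboxylate forms O–C6, closing the trans-fused α-methylene lactone with retention at C6. The precursor is an open-chain 2-boryl homoallylic carbonate from an anti-selective allenylzinc addition; the ten-membered ring is closed later by ring-closing metathesis at C1=C10.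

Key step: step 12

Remark: atom labels C-1 to C-15 follow the germacrane numbering of the target (lactone O–C-6, C-7, C-11, C-12; exocyclic C-13; ester carbon C-14; methyl C-15).

Step 1
Reactants: 1 4,6-O-[(R)-benzylidene]-D-glucopyranose
Product: 2 2,4-O-[(R)-benzylidene]-D-erythrose
Conditions: NaIO4 (2.2 equiv), NaHCO3, H2O, 0 °C → rt
Reagents that add atoms: none
Why: Malaprade glycol cleavage cuts C1–C2 and C2–C3 of the sugar and the formate left on O-5 hydrolyses, so glucose C-3 to C-6 emerge as the erythrose acetal with the future C-7 and C-8 stereocentres untouched and the future C-8 hydroxyl alone free.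

Step 2
Reactants: 2 2,4-O-[(R)-benzylidene]-D-erythrose
Product: 3 (2R,4S,5R)-4-ethynyl-2-phenyl-1,3-dioxan-5-ol
Conditions: dimethyl (1-diazo-2-oxopropyl)phosphonate, K2CO3, MeOH, 0 °C → rt
Reagents that add atoms: dimethyl (1-diazo-2-oxopropyl)phosphonate, COP(=O)(OC)C(=[N+]=[N-])C(C)=O
Why: Seyferth–Gilbert homologation in its Ohira–Bestmann form turns the aldehyde into the terminal alkyne (future C-11≡C-13) under mild carbonate base, the α-centre being locked in the dioxane ring.

Step 3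
Reactants: 3 (2R,4S,5R)-4-ethynyl-2-phenyl-1,3-dioxan-5-ol
Product: 4 (2R,4S,5R)-4-ethynyl-5-[(4-methoxybenzyl)oxy]-2-phenyl-1,3-dioxane
Conditions: NaH (1.05 equiv), 4-methoxybenzyl chloride, Bu4NI (cat.), DMF, 0 °C → rt
Reagents that add atoms: 4-methoxybenzyl chloride, COc1ccc(CCl)cc1
Why: Williamson etherification of the secondary alkoxide (far more acidic than the alkyne C–H) installs the PMB ether that later serves as the chelating group on C-8.

Step 4
Reactants: 4 (2R,4S,5R)-4-ethynyl-5-[(4-methoxybenzyl)oxy]-2-phenyl-1,3-dioxane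
Product: 5 (2R,3S)-2-[(4-methoxybenzyl)oxy]pent-4-yne-1,3-diol
Conditions: AcOH/H2O (4:1), 45 °C
Reagents that add atoms: none
Why: Acid hydrolysis of the benzylidene acetal frees the primary (C-9) and propargylic (C-7) hydroxyls while the PMB ether and the alkyne are stable to aqueous acetic acid.

Step 5
Reactants: 5 (2R,3S)-2-[(4-methoxybenzyl)oxy]pent-4-yne-1,3-diol
Product: 7 (3S,4R)-5-[(tert-butyldimethylsilyl)oxy]-4-[(4-methoxybenzyl)oxy]pent-1-yn-3-yl methanesulfonate, via silyl ether 6 (not isolated)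
Conditions: TBSCl (1.05 equiv), imidazole, CH2Cl2, −20 °C; then MsCl, Et3N, −20 → 0 °C
Reagents that add atoms: tert-butyldimethylsilyl chloride, CC(C)(C)[Si](C)(C)Cl; methanesulfonyl chloride, CS(=O)(=O)Cl
Why: The primary hydroxyl is silylated selectively on steric grounds and the remaining propargylic hydroxyl is then O-sulfonylated in the same flask, with retention at C-7.

Step 6
Reactants: 8 ethyl but-2-ynoate; 9 but-3-en-1-ylmagnesium bromide
Product: 10 ethyl (2E)-3-methylhepta-2,6-dienoate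
Conditions: 9, CuI (1.1 equiv), THF, −78 °C; then 8, −78 °C; NH4Cl aq. at −78 °C
Reagents that add atoms: none
Why: syn-Carbocupration of the ynoate at low temperature places the butenyl group and the new hydrogen cis, which fixes the E trisubstituted olefin (future C-4=C-5 with C-15 methyl).

Step 7
Reactants: 10 ethyl (2E)-3-methylhepta-2,6-dienoate
Product: 11 (2E)-3-methylhepta-2,6-dien-1-ol
Conditions: iBu2AlH (2.2 equiv), CH2Cl2, −78 → 0 °C
Reagents that add atoms: none
Why: 1,2-Reduction of the enoate by the aluminium hydride gives the allylic alcohol without touching either olefin.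

Step 8
Reactants: 11 (2E)-3-methylhepta-2,6-dien-1-ol
Product: 12 (2E)-3-methylhepta-2,6-dienal
Conditions: MnO2, CH2Cl2, rt
Reagents that add atoms: none
Why: Allylic oxidation with manganese dioxide gives the enal (future C-6 aldehyde) without E/Z isomerisation.

Step 9
Reactants: 7 (3S,4R)-5-[(tert-butyldimethylsilyl)oxy]-4-[(4-methoxybenzyl)oxy]pent-1-yn-3-yl methanesulfonate; 12 (2E)-3-methylhepta-2,6-dienal
Product: 14 (2S,3S,4R,5E)-1-[(tert-butyldimethylsilyl)oxy]-3-ethynyl-2-[(4-methoxybenzyl)oxy]-6-methyldeca-5,9-dien-4-ol, via allenylzinc 13 (not isolated)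
Conditions: Pd(OAc)2 (5 mol%), PPh3 (5 mol%), Et2Zn (3 equiv), THF, −78 → −20 °C
Reagents that add atoms: none
Why: Marshall–Tamaru propargylation: anti SN2′ oxidative addition of zerovalent palladium, transmetalation to allenylzinc 13 and a closed SE2′ transition state should give the anti homopropargylic alcohol, C-7 being set with net inversion of the mesylate centre (chirality transfer through the allene axis) and C-6 by the chair-like transition state that places the alkenyl group of the aldehyde anti to the C-8 chain.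

Step 10
Reactants: 14 (2S,3S,4R,5E)-1-[(tert-butyldimethylsilyl)oxy]-3-ethynyl-2-[(4-methoxybenzyl)oxy]-6-methyldeca-5,9-dien-4-ol
Product: 16 (2S,3S,4R,5E)-1-[(tert-butyldimethylsilyl)oxy]-2-[(4-methoxybenzyl)oxy]-6-methyl-3-[1-(4,4,5,5-tetramethyl-1,3,2-dioxaborolan-2-yl)ethenyl]deca-5,9-dien-4-ol, via alkenylalane 15 (not isolated)
Conditions: NiCl2(dppp) (3 mol%), iBu2AlH (2.3 equiv), THF, 0 → 22 °C; then 2-methoxy-4,4,5,5-tetramethyl-1,3,2-dioxaborolane, 0 → 22 °C; Rochelle salt work-up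
Reagents that add atoms: 2-methoxy-4,4,5,5-tetramethyl-1,3,2-dioxaborolane, COB1OC(C)(C)C(C)(C)O1
Why: Nickel-catalysed α-selective hydroalumination of the terminal alkyne (the bisphosphine directs aluminium to the internal carbon C-11; one hydride equivalent is spent on the hydroxyl) followed by aluminium-to-boron exchange with the methoxyboronate should give the 1,1-disubstituted alkenylboronate.

Step 11
Reactants: 16 (2S,3S,4R,5E)-1-[(tert-butyldimethylsilyl)oxy]-2-[(4-methoxybenzyl)oxy]-6-methyl-3-[1-(4,4,5,5-tetramethyl-1,3,2-dioxaborolan-2-yl)ethenyl]deca-5,9-dien-4-ol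
Product: 17 tert-butyl carbonate of 16 at the C-6 hydroxyl
Conditions: Boc2O, DMAP (cat.), Et3N, CH2Cl2, rt
Reagents that add atoms: di-tert-butyl dicarbonate, CC(C)(C)OC(=O)OC(=O)OC(C)(C)C
Why: DMAP-catalysed O-acylation turns the allylic C-6 hydroxyl into a base-stable carbonate leaving group with retention of configuration.

Step 12
Reactants: 17 tert-butyl carbonate of 16 at the C-6 hydroxyl
Product: 19 (4S,5R)-4-[(1S)-2-[(tert-butyldimethylsilyl)oxy]-1-[(4-methoxybenzyl)oxy]ethyl]-3-methylidene-5-[(1E)-2-methylhexa-1,5-dien-1-yl]oxolan-2-one, via potassium carboxylate 18 (not isolated)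
Conditions: (IPr)CuCl (5 mol%; IPr = 1,3-bis(2,6-diisopropylphenyl)imidazol-2-ylidene), KOtBu (1.1 equiv), CO2 (1 atm), THF, 65 °C; then Pd(PPh3)4 (5 mol%), CO2 (1 atm), 45 °C
Reagents that add atoms: carbon dioxide, O=C=O
Why: (IPr)Cu–OtBu takes over the C-11 alkenyl group from boron and CO2 inserts into the C-11–Cu bond to give acrylate carboxylate 18 (new C-11–C-12 bond); zerovalent palladium then ionises the C-6 tert-butyl carbonate anti to its C–O bond to a π-allyl complex spanning C-4 to C-6, which the tethered carboxylate oxygen attacks at C-6 anti to palladium (new O–C-6 bond). The closest known reaction types are the copper-catalysed carboxylation of alkenylboronic esters with CO2 and the Tsuji–Trost lactonisation of carboxylates onto allylic carbonates, here run in one flask. The only ring closed is the γ-lactone, by 5-exo attack on the π-allyl terminus, the C-4=C-5 olefin staying exocyclic to it. No stereocentre is made from scratch: C-6 keeps the configuration set in step 9 through double inversion, and because ionisation of the allylic lactone is reversible the thermodynamically preferred 6,7-trans lactone should also result from equilibration. The step needs C-6 over C-4 attack and retention of the 4E geometry, secured by the five- versus seven-membered ring size, the tertiary nature of C-4 and the syn π-allyl that forms from the E olefin and cannot isomerise through its tertiary terminus. CO2 insertion must also outrun attack of the alkenylcopper on the carbonate, which the CO2 atmosphere and the low nucleophilicity of the carbene-ligated alkenylcopper towards carbonates should secure.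

Step 13
Reactants: 19 (4S,5R)-4-[(1S)-2-[(tert-butyldimethylsilyl)oxy]-1-[(4-methoxybenzyl)oxy]ethyl]-3-methylidene-5-[(1E)-2-methylhexa-1,5-dien-1-yl]oxolan-2-one
Product: 20 (4S,5R)-4-[(1S)-2-hydroxy-1-[(4-methoxybenzyl)oxy]ethyl]-3-methylidene-5-[(1E)-2-methylhexa-1,5-dien-1-yl]oxolan-2-one
Conditions: HF·pyridine, pyridine, THF, 0 °C → rt
Reagents that add atoms: none
Why: Buffered fluoride cleaves the primary silyl ether while the lactone, the PMB ether and the exo-methylene group are stable.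

Step 14
Reactants: 20 (4S,5R)-4-[(1S)-2-hydroxy-1-[(4-methoxybenzyl)oxy]ethyl]-3-methylidene-5-[(1E)-2-methylhexa-1,5-dien-1-yl]oxolan-2-one
Product: 21 (2S)-2-[(4-methoxybenzyl)oxy]-2-[(2R,3S)-4-methylidene-2-[(1E)-2-methylhexa-1,5-dien-1-yl]-5-oxooxolan-3-yl]acetaldehyde
Conditions: Dess–Martin periodinane, NaHCO3, CH2Cl2, 0 °C → rt
Reagents that add atoms: none
Why: Buffered Dess–Martin oxidation gives the α-alkoxy aldehyde (C-9) without epimerisation at C-8; the aldehyde is used directly.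

Step 15
Reactants: 22 methyl 2-bromopropanoate
Product: 23 methyl 2-(phenylselanyl)propanoate
Conditions: (PhSe)2, NaBH4, EtOH, 0 °C; then 22, 0 °C → rt
Reagents that add atoms: diphenyl diselenide, c1ccc(cc1)[Se][Se]c1ccccc1
Why: SN2 displacement of the α-bromide by benzeneselenolate made in the flask gives the α-seleno ester, a masked acrylate.

Step 16
Reactants: 23 methyl 2-(phenylselanyl)propanoate
Product: 24 [(1-methoxy-2-(phenylselanyl)prop-1-en-1-yl)oxy]trimethylsilane
Conditions: LiN(iPr)2, THF, −78 °C; then Me3SiCl, −78 °C → rt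
Reagents that add atoms: chlorotrimethylsilane, C[Si](C)(C)Cl
Why: Kinetic enolisation and O-silylation give the ketene silyl acetal; its E/Z composition is irrelevant because the C-10 centre is destroyed in step 18.

Step 17
Reactants: 21 (2S)-2-[(4-methoxybenzyl)oxy]-2-[(2R,3S)-4-methylidene-2-[(1E)-2-methylhexa-1,5-dien-1-yl]-5-oxooxolan-3-yl]acetaldehyde; 24 [(1-methoxy-2-(phenylselanyl)prop-1-en-1-yl)oxy]trimethylsilane
Product: 25 methyl (3R,4S)-3-hydroxy-4-[(4-methoxybenzyl)oxy]-2-methyl-4-[(2R,3S)-4-methylidene-2-[(1E)-2-methylhexa-1,5-dien-1-yl]-5-oxooxolan-3-yl]-2-(phenylselanyl)butanoate (both C-10 epimers)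
Conditions: MgBr2·OEt2 (3 equiv), CH2Cl2, −78 → −30 °C; then 1 M HCl/THF, 0 °C
Reagents that add atoms: none
Why: Chelation-controlled Mukaiyama aldol: magnesium bridges the aldehyde oxygen and the C-8 PMB ether oxygen and the ketene acetal attacks the face opposite the C-7 substituent (Cram chelate), which should set C-9 syn to C-8; the aldehyde reacts far faster than the exo-methylene lactone.

Step 18
Reactants: 25 methyl (3R,4S)-3-hydroxy-4-[(4-methoxybenzyl)oxy]-2-methyl-4-[(2R,3S)-4-methylidene-2-[(1E)-2-methylhexa-1,5-dien-1-yl]-5-oxooxolan-3-yl]-2-(phenylselanyl)butanoate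
Product: 27 methyl (3S,4S)-3-hydroxy-4-[(4-methoxybenzyl)oxy]-2-methylidene-4-[(2R,3S)-4-methylidene-2-[(1E)-2-methylhexa-1,5-dien-1-yl]-5-oxooxolan-3-yl]butanoate, via selenoxide 26 (not isolated)
Conditions: mCPBA (1.05 equiv), CH2Cl2, −78 °C; then iPr2NH, −78 °C → rt
Reagents that add atoms: none
Why: Selenoxide syn-elimination runs away from the carbinol carbon into the methyl group and so unveils the 1,1-disubstituted acrylate (C-10=CH2 with C-14 ester); selenium is oxidised at −78 °C faster than any olefin.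

Step 19
Reactants: 27 methyl (3S,4S)-3-hydroxy-4-[(4-methoxybenzyl)oxy]-2-methylidene-4-[(2R,3S)-4-methylidene-2-[(1E)-2-methylhexa-1,5-dien-1-yl]-5-oxooxolan-3-yl]butanoate
Product: 28 methyl (3S,4S)-3-acetoxy-4-[(4-methoxybenzyl)oxy]-2-methylidene-4-[(2R,3S)-4-methylidene-2-[(1E)-2-methylhexa-1,5-dien-1-yl]-5-oxooxolan-3-yl]butanoate
Conditions: Ac2O, pyridine, DMAP (cat.), CH2Cl2, 0 °C
Reagents that add atoms: acetic anhydride, CC(=O)OC(C)=O
Why: Acylation of the allylic C-9 hydroxyl installs the acetate of the target with retention; low temperature and catalytic DMAP avoid allylic transposition.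

Step 20
Reactants: 28 methyl (3S,4S)-3-acetoxy-4-[(4-methoxybenzyl)oxy]-2-methylidene-4-[(2R,3S)-4-methylidene-2-[(1E)-2-methylhexa-1,5-dien-1-yl]-5-oxooxolan-3-yl]butanoate
Product: 29 methyl (6R,7S,8S,9S)-9-acetoxy-8-[(4-methoxybenzyl)oxy]germacra-1(10),4,11(13)-trien-12,6-olid-14-oate (4E; C-2 and C-9 cis on C-1=C-10)
Conditions: second-generation Hoveyda–Grubbs catalyst RuCl2(H2IMes)(=CH-C6H4-2-OiPr) (15 mol%), toluene (0.5 mM), 80 °C
Reagents that add atoms: none
Why: Ring-closing metathesis: the ruthenium carbene forms at the monosubstituted C-1 olefin and closes onto the acrylate methylene, and the ten-membered ring that already holds the E C-4=C-5 olefin should allow only the ring-cis C-1=C-10 geometry of the target.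

Step 21
Reactants: 29 methyl (6R,7S,8S,9S)-9-acetoxy-8-[(4-methoxybenzyl)oxy]germacra-1(10),4,11(13)-trien-12,6-olid-14-oate
Product: 30 methyl (6R,7R,8S,9S)-9-acetoxy-8-hydroxygermacra-1(10),4,11(13)-trien-12,6-olid-14-oate
Conditions: DDQ, CH2Cl2/pH 7 buffer, 0 °C → rt
Reagents that add atoms: none
Why: Oxidative cleavage of the PMB ether under neutral conditions frees the C-8 hydroxyl without acetyl migration; the bridged geometry disfavours lactonisation onto the C-14 ester.

Step 22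
Reactants: 31 methyl 2-(hydroxymethyl)prop-2-enoate
Product: 32 methyl 2-{[(tert-butyldimethylsilyl)oxy]methyl}prop-2-enoate
Conditions: TBSCl, imidazole, CH2Cl2, 0 °C → rt
Reagents that add atoms: tert-butyldimethylsilyl chloride, CC(C)(C)[Si](C)(C)Cl
Why: Silylation protects the primary allylic hydroxyl of the acyl donor.

Step 23
Reactants: 32 methyl 2-{[(tert-butyldimethylsilyl)oxy]methyl}prop-2-enoate
Product: 33 2-{[(tert-butyldimethylsilyl)oxy]methyl}prop-2-enoic acid
Conditions: LiOH, THF/H2O, 0 °C; then 1 M HCl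
Reagents that add atoms: lithium hydroxide, [Li+].[OH-]
Why: Saponification of the methyl ester at 0 °C gives the acid while the silyl ether survives.

Step 24
Reactants: 30 methyl (6R,7R,8S,9S)-9-acetoxy-8-hydroxygermacra-1(10),4,11(13)-trien-12,6-olid-14-oate; 33 2-{[(tert-butyldimethylsilyl)oxy]methyl}prop-2-enoic acid
Product: 35 methyl (6R,7S,8S,9S)-9-acetoxy-8-[(2-{[(tert-butyldimethylsilyl)oxy]methyl}prop-2-enoyl)oxy]germacra-1(10),4,11(13)-trien-12,6-olid-14-oate, via mixed anhydride 34 (not isolated)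
Conditions: 2,4,6-trichlorobenzoyl chloride, Et3N, THF, rt; then 30, DMAP, toluene, 0 °C → rt
Reagents that add atoms: none
Why: Yamaguchi esterification through the mixed anhydride acylates the hindered C-8 hydroxyl with retention, acyl transfer from the acylpyridinium being faster than migration of the neighbouring acetate.

Step 25
Reactants: 35 methyl (6R,7S,8S,9S)-9-acetoxy-8-[(2-{[(tert-butyldimethylsilyl)oxy]methyl}prop-2-enoyl)oxy]germacra-1(10),4,11(13)-trien-12,6-olid-14-oate
Product: 36 CNP0291058.1, methyl (6R,7S,8S,9S)-9-acetoxy-8-{[2-(hydroxymethyl)prop-2-enoyl]oxy}germacra-1(10),4,11(13)-trien-12,6-olid-14-oate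
Conditions: HF·pyridine, pyridine, THF, 0 °C → rt
Reagents that add atoms: none
Why: Buffered fluoride removes the primary silyl ether while the three esters, the lactone and both acrylate units are left intact.

Compound list
1 | 4,6-O-[(R)-benzylidene]-D-glucopyranose (anomeric mixture) | c3ccccc3[C@@H]2OC[C@H]1OC(O)[C@H](O)[C@@H](O)[C@@H]1O2 | starting material
2 | 2,4-O-[(R)-benzylidene]-D-erythrose, (2R,4R,5R)-5-hydroxy-2-phenyl-1,3-dioxane-4-carbaldehyde (handled as its hemiacetal dimer) | c2ccccc2[C@@H]1OC[C@@H](O)[C@H](C=O)O1 | intermediate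
3 | (2R,4S,5R)-4-ethynyl-2-phenyl-1,3-dioxan-5-ol | c2ccccc2[C@@H]1OC[C@@H](O)[C@H](C#C)O1 | intermediate
4 | (2R,4S,5R)-4-ethynyl-5-[(4-methoxybenzyl)oxy]-2-phenyl-1,3-dioxane | c2ccccc2[C@@H]1OC[C@@H](OCc3ccc(OC)cc3)[C@H](C#C)O1 | intermediate
5 | (2R,3S)-2-[(4-methoxybenzyl)oxy]pent-4-yne-1,3-diol | OC[C@@H](OCc1ccc(OC)cc1)[C@@H](O)C#C | intermediate
6 | (3S,4R)-5-[(tert-butyldimethylsilyl)oxy]-4-[(4-methoxybenzyl)oxy]pent-1-yn-3-ol | CC(C)(C)[Si](C)(C)OC[C@@H](OCc1ccc(OC)cc1)[C@@H](O)C#C | intermediate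
7 | (3S,4R)-5-[(tert-butyldimethylsilyl)oxy]-4-[(4-methoxybenzyl)oxy]pent-1-yn-3-yl methanesulfonate | CC(C)(C)[Si](C)(C)OC[C@@H](OCc1ccc(OC)cc1)[C@@H](OS(C)(=O)=O)C#C | intermediate
8 | ethyl but-2-ynoate | CC#CC(=O)OCC | starting material
9 | but-3-en-1-ylmagnesium bromide | C=CCC[Mg]Br | starting material
10 | ethyl (2E)-3-methylhepta-2,6-dienoate | CCOC(=O)/C=C(\C)CCC=C | intermediate
11 | (2E)-3-methylhepta-2,6-dien-1-ol | OC/C=C(\C)CCC=C | intermediate
12 | (2E)-3-methylhepta-2,6-dienal | O=C/C=C(\C)CCC=C | intermediate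
13 | ethyl[(4S)-5-[(tert-butyldimethylsilyl)oxy]-4-[(4-methoxybenzyl)oxy]penta-1,2-dien-1-yl]zinc, allene axis as formed by anti SN2′ displacement | CC[Zn]C([H])=[C@@]=C([H])[C@H](OCc1ccc(OC)cc1)CO[Si](C)(C)C(C)(C)C | intermediate
14 | (2S,3S,4R,5E)-1-[(tert-butyldimethylsilyl)oxy]-3-ethynyl-2-[(4-methoxybenzyl)oxy]-6-methyldeca-5,9-dien-4-ol (C-6 R, C-7 S, C-8 S) | CC(C)(C)[Si](C)(C)OC[C@@H](OCc1ccc(OC)cc1)[C@@H](C#C)[C@H](O)/C=C(\C)CCC=C | intermediate
15 | diisobutylaluminium alkoxide of the C-11 diisobutylalumino-ethenyl analogue of 14 | CC(C)(C)[Si](C)(C)OC[C@@H](OCc1ccc(OC)cc1)[C@@H](C(=C)[Al](CC(C)C)CC(C)C)[C@H](O[Al](CC(C)C)CC(C)C)/C=C(\C)CCC=C | intermediate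
16 | (2S,3S,4R,5E)-1-[(tert-butyldimethylsilyl)oxy]-2-[(4-methoxybenzyl)oxy]-6-methyl-3-[1-(4,4,5,5-tetramethyl-1,3,2-dioxaborolan-2-yl)ethenyl]deca-5,9-dien-4-ol | CC(C)(C)[Si](C)(C)OC[C@@H](OCc1ccc(OC)cc1)[C@@H](C(=C)B1OC(C)(C)C(C)(C)O1)[C@H](O)/C=C(\C)CCC=C | intermediate
17 | tert-butyl (2S,3S,4R,5E)-1-[(tert-butyldimethylsilyl)oxy]-2-[(4-methoxybenzyl)oxy]-6-methyl-3-[1-(4,4,5,5-tetramethyl-1,3,2-dioxaborolan-2-yl)ethenyl]deca-5,9-dien-4-yl carbonate | CC(C)(C)[Si](C)(C)OC[C@@H](OCc1ccc(OC)cc1)[C@@H](C(=C)B1OC(C)(C)C(C)(C)O1)[C@H](OC(=O)OC(C)(C)C)/C=C(\C)CCC=C | intermediate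
18 | potassium (3S,4R,5E)-4-[(tert-butoxycarbonyl)oxy]-3-[(1S)-2-[(tert-butyldimethylsilyl)oxy]-1-[(4-methoxybenzyl)oxy]ethyl]-6-methyl-2-methylidenedeca-5,9-dienoate | [K+].CC(C)(C)[Si](C)(C)OC[C@@H](OCc1ccc(OC)cc1)[C@@H](C(=C)C(=O)[O-])[C@H](OC(=O)OC(C)(C)C)/C=C(\C)CCC=C | intermediate
19 | (4S,5R)-4-[(1S)-2-[(tert-butyldimethylsilyl)oxy]-1-[(4-methoxybenzyl)oxy]ethyl]-3-methylidene-5-[(1E)-2-methylhexa-1,5-dien-1-yl]oxolan-2-one | CC(C)(C)[Si](C)(C)OC[C@@H](OCc1ccc(OC)cc1)[C@H]1C(=C)C(=O)O[C@@H]1/C=C(\C)CCC=C | intermediate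
20 | (4S,5R)-4-[(1S)-2-hydroxy-1-[(4-methoxybenzyl)oxy]ethyl]-3-methylidene-5-[(1E)-2-methylhexa-1,5-dien-1-yl]oxolan-2-one | OC[C@@H](OCc1ccc(OC)cc1)[C@H]1C(=C)C(=O)O[C@@H]1/C=C(\C)CCC=C | intermediate
21 | (2S)-2-[(4-methoxybenzyl)oxy]-2-[(2R,3S)-4-methylidene-2-[(1E)-2-methylhexa-1,5-dien-1-yl]-5-oxooxolan-3-yl]acetaldehyde | O=C[C@@H](OCc1ccc(OC)cc1)[C@H]1C(=C)C(=O)O[C@@H]1/C=C(\C)CCC=C | intermediate
22 | methyl 2-bromopropanoate (racemic) | COC(=O)C(C)Br | starting material
23 | methyl 2-(phenylselanyl)propanoate (racemic) | COC(=O)C(C)[Se]c1ccccc1 | intermediate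
24 | [(1-methoxy-2-(phenylselanyl)prop-1-en-1-yl)oxy]trimethylsilane (E/Z mixture) | COC(O[Si](C)(C)C)=C(C)[Se]c1ccccc1 | intermediate
25 | methyl (3R,4S)-3-hydroxy-4-[(4-methoxybenzyl)oxy]-2-methyl-4-[(2R,3S)-4-methylidene-2-[(1E)-2-methylhexa-1,5-dien-1-yl]-5-oxooxolan-3-yl]-2-(phenylselanyl)butanoate (both C-2 epimers) | COC(=O)C(C)([Se]c1ccccc1)[C@H](O)[C@@H](OCc1ccc(OC)cc1)[C@H]1C(=C)C(=O)O[C@@H]1/C=C(\C)CCC=C | intermediate
26 | selenoxide of 25 | COC(=O)C(C)([Se](=O)c1ccccc1)[C@H](O)[C@@H](OCc1ccc(OC)cc1)[C@H]1C(=C)C(=O)O[C@@H]1/C=C(\C)CCC=C | intermediate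
27 | methyl (3S,4S)-3-hydroxy-4-[(4-methoxybenzyl)oxy]-2-methylidene-4-[(2R,3S)-4-methylidene-2-[(1E)-2-methylhexa-1,5-dien-1-yl]-5-oxooxolan-3-yl]butanoate | C=C(C(=O)OC)[C@H](O)[C@@H](OCc1ccc(OC)cc1)[C@H]1C(=C)C(=O)O[C@@H]1/C=C(\C)CCC=C | intermediate
28 | methyl (3S,4S)-3-acetoxy-4-[(4-methoxybenzyl)oxy]-2-methylidene-4-[(2R,3S)-4-methylidene-2-[(1E)-2-methylhexa-1,5-dien-1-yl]-5-oxooxolan-3-yl]butanoate | C=C(C(=O)OC)[C@H](OC(C)=O)[C@@H](OCc1ccc(OC)cc1)[C@H]1C(=C)C(=O)O[C@@H]1/C=C(\C)CCC=C | intermediate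
29 | methyl (6R,7S,8S,9S)-9-acetoxy-8-[(4-methoxybenzyl)oxy]germacra-1(10),4,11(13)-trien-12,6-olid-14-oate (4E; C-2 and C-9 cis on C-1=C-10) | COc1ccc(CO[C@H]2[C@H]3C(=C)C(=O)O[C@@H]3/C=C(\C)CC/C=C(/C(=O)OC)[C@@H]2OC(C)=O)cc1 | intermediate
30 | methyl (6R,7R,8S,9S)-9-acetoxy-8-hydroxygermacra-1(10),4,11(13)-trien-12,6-olid-14-oate | O[C@H]1[C@H]2C(=C)C(=O)O[C@@H]2/C=C(\C)CC/C=C(/C(=O)OC)[C@@H]1OC(C)=O | intermediate
31 | methyl 2-(hydroxymethyl)prop-2-enoate | C=C(CO)C(=O)OC | starting material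
32 | methyl 2-{[(tert-butyldimethylsilyl)oxy]methyl}prop-2-enoate | C=C(CO[Si](C)(C)C(C)(C)C)C(=O)OC | intermediate
33 | 2-{[(tert-butyldimethylsilyl)oxy]methyl}prop-2-enoic acid | C=C(CO[Si](C)(C)C(C)(C)C)C(=O)O | intermediate
34 | 2-{[(tert-butyldimethylsilyl)oxy]methyl}prop-2-enoic 2,4,6-trichlorobenzoic anhydride | C=C(CO[Si](C)(C)C(C)(C)C)C(=O)OC(=O)c1c(Cl)cc(Cl)cc1Cl | intermediate
35 | methyl (6R,7S,8S,9S)-9-acetoxy-8-[(2-{[(tert-butyldimethylsilyl)oxy]methyl}prop-2-enoyl)oxy]germacra-1(10),4,11(13)-trien-12,6-olid-14-oate | C=C(CO[Si](C)(C)C(C)(C)C)C(=O)O[C@H]1[C@H]2C(=C)C(=O)O[C@@H]2/C=C(\C)CC/C=C(/C(=O)OC)[C@@H]1OC(C)=O | intermediate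
36 | CNP0291058.1, methyl (6R,7S,8S,9S)-9-acetoxy-8-{[2-(hydroxymethyl)prop-2-enoyl]oxy}germacra-1(10),4,11(13)-trien-12,6-olid-14-oate | C=C(CO)C(=O)O[C@H]1[C@H]2C(=C)C(=O)O[C@@H]2/C=C(\C)CC/C=C(/C(=O)OC)[C@@H]1OC(C)=O | target

Total step count: 25. Longest linear sequence: 18 steps (steps 1–5, 9–14, 17–21, 24 and 25).

Steps most likely to fail

1. Step 20 (ring-closing metathesis). Intermolecular metathesis of the terminal olefin (oligomerisation) may outpace closure of the strained ten-membered ring onto the hindered, electron-poor 1,1-disubstituted acrylate. The fallback closes the ring at C-9–C-10 by a Nozaki–Hiyama–Kishi reaction; it sets out from 19 and comes back at 29. Dihydroxylation of the monosubstituted terminal olefin of 19 (OsO4 cat., N-methylmorpholine N-oxide; the C-4=C-5 olefin is deactivated by the allylic lactone oxygen and the exo-methylene by its carbonyl) and NaIO4 cleavage would give the C-1 aldehyde F1. A Wittig reaction with methyl iodo(triphenylphosphoranylidene)acetate (from Ph3P=CHCO2Me and N-iodosuccinimide) would give the (Z)-2-iodoenoate F2, in which C-2 is already trans to the ester. HF·pyridine would give the primary alcohol F3 and Dess–Martin oxidation the α-alkoxy aldehyde F4. CrCl2 with NiCl2 (cat.) in DMSO/THF at high dilution would close the ring with retention of the olefin geometry to the macrocyclic C-9 alcohol F5, whose C-9 configuration would rest on the macrocyclic transition state and would have to be verified. Acetylation (Ac2O, pyridine) would return to 29.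

2. Step 12 (carboxylative lactonisation). The alkenylcopper may attack the allylic carbonate, or the π-allyl complex may lose a β-hydride to a triene before the carboxylate captures it. The fallback sets out from 16 and comes back at 19. The unprotected boronate 16 would be carboxylated under the same copper conditions ((IPr)CuCl, KOtBu 2.1 equiv, CO2, THF, 65 °C) and acidified to the γ-hydroxy acrylic acid F6. Conventional lactonisation (pyridinium p-toluenesulfonate, CH2Cl2, rt), in which the C-6 hydroxyl attacks the acid with retention, would then give 19.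

3. Step 10 (hydroalumination–borylation). Markovnikov selectivity may erode at the branched propargylic position and the terminal olefin may be hydroaluminated competitively. The fallback sets out from 14 and comes back at 16. Bromoboration of the alkyne with B-bromo-9-borabicyclo[3.3.1]nonane (CH2Cl2, 0 °C), which places bromine on the internal carbon, followed by protodeboronation with AcOH would give the 2-bromoalkene F7. Miyaura borylation (PdCl2(dppf), bis(pinacolato)diboron, KOPh, toluene, 50 °C) would then give 16.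

Further compounds
F1 | step 20 | (4E)-6-[(2R,3S)-3-[(1S)-2-[(tert-butyldimethylsilyl)oxy]-1-[(4-methoxybenzyl)oxy]ethyl]-4-methylidene-5-oxooxolan-2-yl]-4-methylhex-4-enal-type C-1 aldehyde of 19 | CC(C)(C)[Si](C)(C)OC[C@@H](OCc1ccc(OC)cc1)[C@H]1C(=C)C(=O)O[C@@H]1/C=C(\C)CCC=O
F2 | step 20 | methyl (2Z,6E)-2-iodo-6-methyl-7-[lactone of 19]hepta-2,6-dienoate, C-9 silyl ether | CC(C)(C)[Si](C)(C)OC[C@@H](OCc1ccc(OC)cc1)[C@H]1C(=C)C(=O)O[C@@H]1/C=C(\C)CC/C=C(\I)C(=O)OC
F3 | step 20 | C-9 primary alcohol of F2 | OC[C@@H](OCc1ccc(OC)cc1)[C@H]1C(=C)C(=O)O[C@@H]1/C=C(\C)CC/C=C(\I)C(=O)OC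
F4 | step 20 | C-9 aldehyde of F2 | O=C[C@@H](OCc1ccc(OC)cc1)[C@H]1C(=C)C(=O)O[C@@H]1/C=C(\C)CC/C=C(\I)C(=O)OC
F5 | step 20 | methyl (6R,7S,8S,9S)-9-hydroxy-8-[(4-methoxybenzyl)oxy]germacra-1(10),4,11(13)-trien-12,6-olid-14-oate | COc1ccc(CO[C@H]2[C@H]3C(=C)C(=O)O[C@@H]3/C=C(\C)CC/C=C(/C(=O)OC)[C@@H]2O)cc1
F6 | step 12 | (3S,4R,5E)-3-[(1S)-2-[(tert-butyldimethylsilyl)oxy]-1-[(4-methoxybenzyl)oxy]ethyl]-4-hydroxy-6-methyl-2-methylidenedeca-5,9-dienoic acid | CC(C)(C)[Si](C)(C)OC[C@@H](OCc1ccc(OC)cc1)[C@@H](C(=C)C(=O)O)[C@H](O)/C=C(\C)CCC=C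
F7 | step 10 | (2S,3S,4R,5E)-3-(1-bromoethenyl)-1-[(tert-butyldimethylsilyl)oxy]-2-[(4-methoxybenzyl)oxy]-6-methyldeca-5,9-dien-4-ol | CC(C)(C)[Si](C)(C)OC[C@@H](OCc1ccc(OC)cc1)[C@@H](C(Br)=C)[C@H](O)/C=C(\C)CCC=C
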